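Numbering: ring A carries primed locants, 1' (OMe), 2' (H), 3' (ether O), 4' (acetyl), 5' (OH), 6' (Me); ring B = B1 (ether O), B2 (OH), B3 (Me), B4 (OMe), B5 (acetyl), B6 (OH).
Retrosynthesis: the O–CH3 bond at 5' (the phenol is stored as a methyl ether) and the bond from 4' to its acetyl group are cut first, then ring B is opened at B5–B6, then the chain is cut at B1–B2 into an aryloxyacetate and a pyrone-derived keto acid, and last the O–CH2 bond at the 3' oxygen.
Enabling feature: ring B is an acylphloroglucinol (oxygen on B2, B4, B6; acetyl on B5) whose fourth oxygen, at B1, lies on the carbon that is the alpha carbon of a polyketide ester between B6 and B2, so the crowded diaryl ether can be made as an alkyl aryl ether on sp3 carbon before ring B exists; the B4 methoxy group is the chain's enol ether.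
Forward: ring A phenol, then aryloxyacetate; hydroxypyrone, then O-methyl pyrone, then ring-opened, ketal-masked acid; a crossed Claisen condensation joins the two; Claisen aromatisation builds ring B (the only ring made); ring A is then acetylated at 4' and its 5' methyl ether cleaved under direction of the new ketone.
Stereochemistry: the target has no stereocentre; the only stereo-elements on the way are the E alkene of the chain, inherited from the pyrone ring, and the racemic C2 centre, which vanishes on aromatisation.

Key step: step 9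

Remark on the chemistry: ring A is carried with methyl ethers at both 1' and 5', so 2' and 4' stay equivalent until the acetyl group is in place; the 5' methyl group is then the only one that the 4' ketone can hand to BCl3.

Step 1
Reactants: 1 2,6-dimethoxytoluene (1,3-dimethoxy-2-methylbenzene)
Product: 3 3,5-dimethoxy-4-methylphenol, via aryl pinacol boronate 2 (not isolated)
Conditions: B2pin2, [Ir(OMe)(cod)]2 (cat.), 4,4'-di-tert-butyl-2,2'-bipyridine (cat.), THF, 80 °C; then KHSO5 (Oxone), acetone/H2O, rt
Reagents that add atoms: bis(pinacolato)diboron, CC1(C)OB(OC1(C)C)B1OC(C)(C)C(C)(C)O1 (boron of 2); potassium peroxymonosulfate KHSO5, [K+].[O-]S(=O)(=O)OO (oxygen of 3)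
Why: Iridium-catalysed aromatic C–H borylation is sterically controlled and should take the only ring C–H of 1 that has no ortho substituent (para to the methyl group), and oxidation of the aryl boronate in the same pot should give the phenol.

Step 2
Reactants: 3 3,5-dimethoxy-4-methylphenol; 4 methyl bromoacetate
Product: 5 methyl 2-(3,5-dimethoxy-4-methylphenoxy)acetate
Conditions: K2CO3, acetone, reflux
Reagents that add atoms: none
Why: Williamson ether synthesis by SN2 attack of an unhindered phenoxide on a primary alpha-bromo ester, which places the future ether bond between the 3' oxygen and B1 on an sp3 carbon.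

Step 3
Reactants: 6 4-hydroxy-3,6-dimethyl-2H-pyran-2-one
Product: 7 4-methoxy-3,6-dimethyl-2H-pyran-2-one
Conditions: Me2SO4, K2CO3, acetone, reflux
Reagents that add atoms: dimethyl sulfate, COS(=O)(=O)OC
Why: O-methylation of the vinylogous acid with a hard methylating agent should give the 4-methoxy-2-pyrone, which fixes the methyl ether that later becomes the B4 methoxy group.

Step 4
Reactants: 7 4-methoxy-3,6-dimethyl-2H-pyran-2-one
Product: 8 methyl (2E)-3-methoxy-2-methyl-5-oxohex-2-enoate (ester carbon and CH2 cis on the alkene)
Conditions: Mg(OMe)2, MeOH, 50 °C; cold aq. NH4Cl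
Reagents that add atoms: magnesium methoxide, C[O-].C[O-].[Mg+2] (methoxy group of the ester)
Why: Methoxide opens the enol lactone by acyl substitution at C2 (pyrone methanolysis), magnesium holds the released ketone enolate so that it does not reclose, and the alkene keeps the cis arrangement that the ring imposed.

Step 5
Reactants: 8 methyl (2E)-3-methoxy-2-methyl-5-oxohex-2-enoate
Product: 9 methyl (2E)-3,5,5-trimethoxy-2-methylhex-2-enoate
Conditions: HC(OMe)3, MeOH, TsOH (cat.), rt; Et3N quench
Reagents that add atoms: trimethyl orthoformate, COC(OC)OC; methanol, CO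
Why: Acid-catalysed ketalisation with an orthoformate as water scavenger masks the methyl ketone, and methanol is chosen so that any exchange at the enol ether is degenerate.

Step 6
Reactants: 9 methyl (2E)-3,5,5-trimethoxy-2-methylhex-2-enoate
Product: 10 (2E)-3,5,5-trimethoxy-2-methylhex-2-enoic acid
Conditions: LiOH, THF/MeOH/H2O, 45 °C; then aq. citric acid to pH 5, 0 °C
Reagents that add atoms: lithium hydroxide, [Li+].[OH-]
Why: Ester saponification leaves the base-stable ketal and enol ether alone, and the buffered, cold acidification should spare the dimethyl ketal.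

Step 7
Reactants: 10 (2E)-3,5,5-trimethoxy-2-methylhex-2-enoic acid; 5 methyl 2-(3,5-dimethoxy-4-methylphenoxy)acetate
Product: 13 methyl (4E)-2-(3,5-dimethoxy-4-methylphenoxy)-5,7,7-trimethoxy-4-methyl-3-oxooct-4-enoate (racemic at C2), via acyl imidazole 11 (not isolated), via lithium ester enolate 12 (not isolated)
Conditions: 10, CDI, THF, rt; separately 5, LiHMDS (2.2 equiv), THF, −78 °C; then add the solution of 11, −78 to −20 °C; aq. NH4Cl
Reagents that add atoms: 1,1'-carbonyldiimidazole, O=C(n1ccnc1)n1ccnc1 (imidazolyl group of 11); lithium hexamethyldisilazide, [Li+].C[Si](C)(C)[N-][Si](C)(C)C (lithium of 12)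
Why: Crossed Claisen condensation of a lithium ester enolate with an acyl imidazole forms the C2–C3 bond, the neutral activation spares the ketal, and the extra equivalent of base takes up the acidic beta-keto ester as it forms.

Step 8
Reactants: 13 methyl (4E)-2-(3,5-dimethoxy-4-methylphenoxy)-5,7,7-trimethoxy-4-methyl-3-oxooct-4-enoate
Product: 14 methyl (4E)-2-(3,5-dimethoxy-4-methylphenoxy)-5-methoxy-4-methyl-3,7-dioxooct-4-enoate (racemic at C2; C3 acyl and C6 methylene cis on the alkene)
Conditions: PPTS (cat.), acetone/H2O, rt
Reagents that add atoms: water, O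
Why: Acid-catalysed ketal hydrolysis of an acyclic dimethyl ketal is far faster than hydrolysis of the vinylogous-ester enol ether, so a weak acid in wet acetone should free only the C7 ketone.

Step 9
Reactants: 14 methyl (4E)-2-(3,5-dimethoxy-4-methylphenoxy)-5-methoxy-4-methyl-3,7-dioxooct-4-enoate
Product: 15 1-[3-(3,5-dimethoxy-4-methylphenoxy)-2,4-dihydroxy-6-methoxy-5-methylphenyl]ethanone
Conditions: Mg(OMe)2 (excess), MeOH, reflux; then cold dilute HCl
Reagents that add atoms: none
Why: Mg(OMe)2 reversibly deprotonates C2 and C6; the C6 carbanion, alpha to the C7 methyl ketone and vinylogous to the C3 carbonyl, adds to the ester carbon C1, methoxide is expelled and the cyclohexadienone enolises to the magnesium phloroglucinolate of ring B, the only irreversible sink in the system. The closest known reaction is the alkoxide- or Mg(OMe)2-induced Claisen aromatisation of 3,5,7-triketo esters and their enol ethers to acylphloroglucinols. Ring B closes in a 6-(enolexo)-exo-trig mode that forms the B5–B6 bond, helped by the E alkene, which holds C3 and C6 cis, and by magnesium chelation of the C1/C3 dicarbonyl unit. No stereocentre is created; the racemic C2 centre becomes the planar carbon B1. The step needs the Claisen fold to beat the aldol fold (C2 onto C7) and retro-Claisen cleavage at C3: the aryloxy group makes the aldol carbon quaternary, so that adduct cannot aromatise without losing a substituent and should revert, while C3 is a vinylogous-ester carbonyl that is further shielded inside the chelated C2 enolate. The C5 enol methyl ether fixes which oxygen is methylated and emerges unchanged as the B4 methoxy group.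

Step 10
Reactants: 15 1-[3-(3,5-dimethoxy-4-methylphenoxy)-2,4-dihydroxy-6-methoxy-5-methylphenyl]ethanone
Product: 16 4-acetyl-2-(3,5-dimethoxy-4-methylphenoxy)-5-methoxy-6-methyl-1,3-phenylene diacetate
Conditions: Ac2O, pyridine, DMAP (cat.), CH2Cl2, rt
Reagents that add atoms: acetic anhydride, CC(=O)OC(C)=O
Why: DMAP-catalysed acetylation masks both ring B phenols, so the Lewis acid of the next step meets no free OH and the acetyl chloride is spent on carbon only.

Step 11
Reactants: 16 4-acetyl-2-(3,5-dimethoxy-4-methylphenoxy)-5-methoxy-6-methyl-1,3-phenylene diacetate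
Product: 17 4-acetyl-2-(2-acetyl-3,5-dimethoxy-4-methylphenoxy)-5-methoxy-6-methyl-1,3-phenylene diacetate
Conditions: AcCl, SnCl4, CH2Cl2, −20 to 0 °C
Reagents that add atoms: acetyl chloride, CC(Cl)=O
Why: Friedel–Crafts acylation can only strike ring A (ring B has no free carbon), its two open positions 2' and 4' are equivalent by symmetry and each lies ortho or para to three oxygen donors, and the first acetyl group deactivates the ring against a second.

Step 12
Reactants: 17 4-acetyl-2-(2-acetyl-3,5-dimethoxy-4-methylphenoxy)-5-methoxy-6-methyl-1,3-phenylene diacetate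
Product: 18 1-[3-(2-acetyl-3,5-dimethoxy-4-methylphenoxy)-2,4-dihydroxy-6-methoxy-5-methylphenyl]ethanone
Conditions: K2CO3, MeOH, 0 °C to rt; aq. NH4Cl
Reagents that add atoms: none
Why: Base-mediated transesterification removes the two aryl acetates, while methyl ethers, ketones and the diaryl ether are inert to carbonate in methanol.

Step 13
Reactants: 18 1-[3-(2-acetyl-3,5-dimethoxy-4-methylphenoxy)-2,4-dihydroxy-6-methoxy-5-methylphenyl]ethanone
Product: 19 leprolomin, 1-[3-(2-acetyl-3-hydroxy-5-methoxy-4-methylphenoxy)-2,4-dihydroxy-6-methoxy-5-methylphenyl]ethanone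
Conditions: BCl3, CH2Cl2, −78 to 0 °C; then H2O
Reagents that add atoms: none
Why: Chelation-directed demethylation with BCl3 cleaves a methyl ether only where its oxygen and a neighbouring free ketone can clasp boron in a six-membered chelate, which is true for the 5' ether alone, because the 1' ether has no carbonyl neighbour and the ring B ketone is already locked to the B6 oxygen as its O–BCl2 chelate.

Compound list
1 | 2,6-dimethoxytoluene (1,3-dimethoxy-2-methylbenzene) | COc1cccc(OC)c1C | starting material
2 | 2-(3,5-dimethoxy-4-methylphenyl)-4,4,5,5-tetramethyl-1,3,2-dioxaborolane (not isolated) | COc1cc(B2OC(C)(C)C(C)(C)O2)cc(OC)c1C | intermediate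
3 | 3,5-dimethoxy-4-methylphenol | COc1cc(O)cc(OC)c1C | intermediate
4 | methyl bromoacetate | COC(=O)CBr | starting material
5 | methyl 2-(3,5-dimethoxy-4-methylphenoxy)acetate | COC(=O)COc1cc(OC)c(C)c(OC)c1 | intermediate
6 | 4-hydroxy-3,6-dimethyl-2H-pyran-2-one | CC1=CC(O)=C(C)C(=O)O1 | starting material
7 | 4-methoxy-3,6-dimethyl-2H-pyran-2-one | CC1=CC(OC)=C(C)C(=O)O1 | intermediate
8 | methyl (2E)-3-methoxy-2-methyl-5-oxohex-2-enoate | COC(=O)/C(C)=C(OC)\CC(C)=O | intermediate
9 | methyl (2E)-3,5,5-trimethoxy-2-methylhex-2-enoate | COC(=O)/C(C)=C(OC)\CC(C)(OC)OC | intermediate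
10 | (2E)-3,5,5-trimethoxy-2-methylhex-2-enoic acid | OC(=O)/C(C)=C(OC)\CC(C)(OC)OC | intermediate
11 | (2E)-1-(1H-imidazol-1-yl)-3,5,5-trimethoxy-2-methylhex-2-en-1-one (not isolated) | O=C(/C(C)=C(OC)\CC(C)(OC)OC)n1ccnc1 | intermediate
12 | lithium enolate of 5, lithium 1-methoxy-2-(3,5-dimethoxy-4-methylphenoxy)ethen-1-olate (enolate geometry not defined; not isolated) | [Li+].COC([O-])=COc1cc(OC)c(C)c(OC)c1 | intermediate
13 | methyl (4E)-2-(3,5-dimethoxy-4-methylphenoxy)-5,7,7-trimethoxy-4-methyl-3-oxooct-4-enoate (racemic at C2) | COC(=O)C(Oc1cc(OC)c(C)c(OC)c1)C(=O)/C(C)=C(OC)\CC(C)(OC)OC | intermediate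
14 | methyl (4E)-2-(3,5-dimethoxy-4-methylphenoxy)-5-methoxy-4-methyl-3,7-dioxooct-4-enoate (racemic at C2) | COC(=O)C(Oc1cc(OC)c(C)c(OC)c1)C(=O)/C(C)=C(OC)\CC(C)=O | intermediate
15 | 1-[3-(3,5-dimethoxy-4-methylphenoxy)-2,4-dihydroxy-6-methoxy-5-methylphenyl]ethanone | COc1cc(Oc2c(O)c(C)c(OC)c(C(C)=O)c2O)cc(OC)c1C | intermediate
16 | 4-acetyl-2-(3,5-dimethoxy-4-methylphenoxy)-5-methoxy-6-methyl-1,3-phenylene diacetate | COc1cc(Oc2c(OC(C)=O)c(C)c(OC)c(C(C)=O)c2OC(C)=O)cc(OC)c1C | intermediate
17 | 4-acetyl-2-(2-acetyl-3,5-dimethoxy-4-methylphenoxy)-5-methoxy-6-methyl-1,3-phenylene diacetate | COc1cc(Oc2c(OC(C)=O)c(C)c(OC)c(C(C)=O)c2OC(C)=O)c(C(C)=O)c(OC)c1C | intermediate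
18 | 1-[3-(2-acetyl-3,5-dimethoxy-4-methylphenoxy)-2,4-dihydroxy-6-methoxy-5-methylphenyl]ethanone | COc1cc(Oc2c(O)c(C)c(OC)c(C(C)=O)c2O)c(C(C)=O)c(OC)c1C | intermediate
19 | leprolomin, 1-[3-(2-acetyl-3-hydroxy-5-methoxy-4-methylphenoxy)-2,4-dihydroxy-6-methoxy-5-methylphenyl]ethanone | COc1cc(Oc2c(O)c(C)c(OC)c(C(C)=O)c2O)c(C(C)=O)c(O)c1C | target

Total step count: 13. Longest linear sequence: 11 steps (6 to 19, steps 3 to 13); the ring A branch (steps 1 and 2) joins at step 7.

Steps most likely to fail

Step 9. Retro-Claisen cleavage of the C2–C3 bond by methoxide, or closure by the aldol mode followed by loss of the ester group, may outrun the Claisen closure, because the aryloxy-bearing C2 is both the most acidic and the most hindered position of the chain. The fallback closes ring B first on the chain that carries no aryloxy group and makes the ether afterwards; it sets out from 10 (through its acyl imidazole 11) and from 3 and comes back at 15. Acyl imidazole 11 would be condensed with the magnesium salt of monomethyl malonate (potassium methyl malonate, MgCl2, Et3N, MeCN; decarboxylative Claisen condensation) to give methyl (4E)-5,7,7-trimethoxy-4-methyl-3-oxooct-4-enoate F1. PPTS in wet acetone would free the ketone to give methyl (4E)-5-methoxy-4-methyl-3,7-dioxooct-4-enoate F2. Mg(OMe)2 in methanol should then fold this unsubstituted chain, the fully precedented case, into 1-(4,6-dihydroxy-2-methoxy-3-methylphenyl)ethanone F3. N-Iodosuccinimide in MeCN would iodinate the single free ring position to give 1-(2,4-dihydroxy-3-iodo-6-methoxy-5-methylphenyl)ethanone F4, and BnBr with K2CO3 in DMF would give 1-[2,4-bis(benzyloxy)-3-iodo-6-methoxy-5-methylphenyl]ethanone F5. An Ullmann-type coupling with phenol 3 (CuI, picolinic acid, K3PO4, DMSO, 100 °C) would give 1-[2,4-bis(benzyloxy)-3-(3,5-dimethoxy-4-methylphenoxy)-6-methoxy-5-methylphenyl]ethanone F6, and hydrogenolysis (H2, Pd/C, EtOAc) would return 15. The price is a hindered coupling at an aromatic carbon in place of the sp3 ether.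

Step 7. C-acylation by the electron-rich, tetrasubstituted acyl imidazole may be slower than proton transfer to the enolate or than self-condensation of the enolate on warming. The fallback replaces the strongly basic lithium enolate by a malonate half-ester under soft enolisation; it sets out from 3 and from 10 (as 11) and comes back at 13. Phenol 3 would be alkylated with dimethyl bromomalonate (K2CO3, acetone) to give dimethyl 2-(3,5-dimethoxy-4-methylphenoxy)malonate F7. Saponification of one ester group (KOH, 1 equiv, MeOH; mild acidification) would give 2-(3,5-dimethoxy-4-methylphenoxy)-3-methoxy-3-oxopropanoic acid F8. Its magnesium salt (MgCl2, Et3N, MeCN/THF) would be acylated by 11 with loss of carbon dioxide (decarboxylative Claisen condensation) to give 13.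

Step 13. With excess BCl3 the second chelatable methyl ether, at B4, may also be lost, or cleavage at the hindered 5' ether may stall. The fallback locks the ring B ketone in a tetracoordinate boron chelate before the Lewis acid is applied, so that only the ring A ketone can direct it; it sets out from 18 and comes back at 19. BF3·OEt2 with iPr2NEt in CH2Cl2 would convert 18 into the difluoroboron chelate of 18 (BF2 bridging the B6 oxygen and the ring B acetyl oxygen) F9. BCl3 at −78 to 0 °C would then cleave the 5' methyl ether to give the difluoroboron chelate of leprolomin (BF2 bridging the B6 oxygen and the ring B acetyl oxygen) F10, and NaOAc in aqueous ethanol at reflux would hydrolyse the chelate to 19.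

Further compounds
F1 | step 9 | methyl (4E)-5,7,7-trimethoxy-4-methyl-3-oxooct-4-enoate | COC(=O)CC(=O)/C(C)=C(OC)\CC(C)(OC)OC
F2 | step 9 | methyl (4E)-5-methoxy-4-methyl-3,7-dioxooct-4-enoate | COC(=O)CC(=O)/C(C)=C(OC)\CC(C)=O
F3 | step 9 | 1-(4,6-dihydroxy-2-methoxy-3-methylphenyl)ethanone | CC(=O)c1c(O)cc(O)c(C)c1OC
F4 | step 9 | 1-(2,4-dihydroxy-3-iodo-6-methoxy-5-methylphenyl)ethanone | CC(=O)c1c(O)c(I)c(O)c(C)c1OC
F5 | step 9 | 1-[2,4-bis(benzyloxy)-3-iodo-6-methoxy-5-methylphenyl]ethanone | CC(=O)c1c(OCc2ccccc2)c(I)c(OCc2ccccc2)c(C)c1OC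
F6 | step 9 | 1-[2,4-bis(benzyloxy)-3-(3,5-dimethoxy-4-methylphenoxy)-6-methoxy-5-methylphenyl]ethanone | COc1cc(Oc2c(OCc3ccccc3)c(C)c(OC)c(C(C)=O)c2OCc2ccccc2)cc(OC)c1C
F7 | step 7 | dimethyl 2-(3,5-dimethoxy-4-methylphenoxy)malonate | COC(=O)C(Oc1cc(OC)c(C)c(OC)c1)C(=O)OC
F8 | step 7 | 2-(3,5-dimethoxy-4-methylphenoxy)-3-methoxy-3-oxopropanoic acid (racemic) | COC(=O)C(Oc1cc(OC)c(C)c(OC)c1)C(O)=O
F9 | step 13 | difluoroboron chelate of 18 (BF2 bridging the B6 oxygen and the ring B acetyl oxygen) | COc1cc(Oc2c(O)c(C)c(OC)c3c2O[B-](F)(F)[O+]=C3C)c(C(C)=O)c(OC)c1C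
F10 | step 13 | difluoroboron chelate of leprolomin (BF2 bridging the B6 oxygen and the ring B acetyl oxygen) | COc1cc(Oc2c(O)c(C)c(OC)c3c2O[B-](F)(F)[O+]=C3C)c(C(C)=O)c(O)c1C
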